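Numbering: unit 1 is the 5,7-dihydroxyflavone (O1–C8a, ring B C1'–C6'); unit 2 is the 8-aryl flavone (double primes, ring B triple primes).

**Plan**
- Ring C of unit 1 is cut first (O1–C2 and the C2–C3 double bond, through a chalcone) to an aldehyde on C1' and a protected phloroacetophenone.
- Ring A of unit 2 is cut at C7''–C8''. C8'', the aryl-bearing carbon between C7''–OH and C8a''–O1'', becomes the benzylic CH2 of a 2-aryl-6-arylmethyl-4-pyranone (ring C of unit 2), and C7'' becomes the ester carbon of an (E)-β-methoxyacrylate on C4a''. Because the aryl group is on C8'' before ring A exists, the choice between C6'' and C8'' never has to be made.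
- The pyranone is cut at C4''–C4a'', C4a''–C8a'' and O1''–C2'' into an arylpropiolic amide, an arylacetic acid and methyl (E)-3-methoxybut-2-enoate.
- Forward: C4 of the crotonate is acylated twice and ring C of unit 2 closes; ring A of unit 2 closes by carbanion Claisen condensation; ring C of unit 1 closes last; one BCl3 step frees all phenols.
- Stereochemistry: the target has no stereocentre. The only stereo-element used is the E enol ether of the crotonate (ester cis to the pyranone), which is consumed in the key step.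

Key step: step 8

Assumption: the 3'–8'' biaryl axis is taken as configurationally labile, since the target is written without an axial descriptor, so no axial control is planned.

**Route**

Step 1
Reactants: 1 4-(benzyloxy)-3-methoxybenzaldehyde
Product: 2 1-(benzyloxy)-4-(2,2-dibromoethenyl)-2-methoxybenzene
Conditions: CBr4, PPh3, CH2Cl2, 0 °C
Reagents that add atoms: carbon tetrabromide, BrC(Br)(Br)Br
Why: Corey–Fuchs dibromo-olefination, in which the ylide formed from CBr4 and PPh3 converts the aryl aldehyde into the 1,1-dibromoalkene by a Wittig reaction that leaves the aryl ethers untouched.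

Step 2
Reactants: 2 1-(benzyloxy)-4-(2,2-dibromoethenyl)-2-methoxybenzene
Product: 4 3-[4-(benzyloxy)-3-methoxyphenyl]-N-methoxy-N-methylprop-2-ynamide, via lithium arylacetylide 3 (not isolated)
Conditions: n-BuLi (2.2 equiv), THF, −78 °C to 0 °C; then ClC(O)N(OMe)Me, −78 °C to rt
Reagents that add atoms: N-methoxy-N-methylcarbamoyl chloride, CON(C)C(Cl)=O
Why: Second half of the Corey–Fuchs sequence, where bromine–lithium exchange and Fritsch–Buttenberg–Wiechell rearrangement give the lithium acetylide, which is acylated by the carbamoyl chloride to the alkynyl N-methoxy-N-methylamide.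

Step 3
Reactants: 5 methyl (E)-3-methoxybut-2-enoate; 4 3-[4-(benzyloxy)-3-methoxyphenyl]-N-methoxy-N-methylprop-2-ynamide
Product: 7 methyl (E)-7-[4-(benzyloxy)-3-methoxyphenyl]-3-methoxy-5-oxohept-2-en-6-ynoate, via lithium dienolate 6 (not isolated)
Conditions: LiN(i-Pr)2, THF, −78 °C; then 4, −78 °C; AcOH quench at −78 °C
Reagents that add atoms: none
Why: Weinreb ketone synthesis with a vinylogous ester enolate, in which the dienolate of the β-methoxycrotonate reacts at its terminal carbon C4 with the non-enolisable alkynyl amide, the N-methoxy-N-methylamide holds the addition at the ketone oxidation level until the cold acidic quench, and the E enol ether (ester cis to the new chain) is carried over.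

Step 4
Reactants: 8 4-(benzyloxy)-3-bromobenzaldehyde
Product: 9 2-[4-(benzyloxy)-3-bromophenyl]-1,3-dioxolane
Conditions: ethylene glycol, TsOH (cat.), toluene, reflux, Dean–Stark trap
Reagents that add atoms: ethylene glycol, OCCO
Why: Acid-catalysed acetalisation with azeotropic removal of water masks the aldehyde as a base-stable 1,3-dioxolane for the organometallic and enolate steps that follow.

Step 5
Reactants: 9 2-[4-(benzyloxy)-3-bromophenyl]-1,3-dioxolane
Product: 10 ethyl [2-(benzyloxy)-5-(1,3-dioxolan-2-yl)phenyl]acetate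
Conditions: BrZnCH2CO2Et, Pd2(dba)3 (cat.), XPhos (cat.), THF, 65 °C
Reagents that add atoms: (2-ethoxy-2-oxoethyl)zinc bromide, CCOC(=O)C[Zn]Br
Why: Negishi-type cross-coupling of a Reformatsky reagent with the aryl bromide (palladium-catalysed α-arylation of an ester zinc enolate), whose nearly neutral conditions tolerate the acetal and whose bulky biarylphosphine allows coupling next to the ortho benzyloxy group.

Step 6
Reactants: 10 ethyl [2-(benzyloxy)-5-(1,3-dioxolan-2-yl)phenyl]acetate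
Product: 11 [2-(benzyloxy)-5-(1,3-dioxolan-2-yl)phenyl]acetic acid
Conditions: LiOH, THF/H2O, rt; then 1 M HCl to pH 4 at 0 °C
Reagents that add atoms: lithium hydroxide, [Li+].[OH-]
Why: Saponification of the ethyl ester, with acidification only to pH 4 in the cold so that the dioxolane stays intact.

Step 7
Reactants: 11 [2-(benzyloxy)-5-(1,3-dioxolan-2-yl)phenyl]acetic acid; 7 methyl (E)-7-[4-(benzyloxy)-3-methoxyphenyl]-3-methoxy-5-oxohept-2-en-6-ynoate
Product: 14 methyl (E)-3-{2-[2-(benzyloxy)-5-(1,3-dioxolan-2-yl)benzyl]-6-[4-(benzyloxy)-3-methoxyphenyl]-4-oxo-4H-pyran-3-yl}-3-methoxyprop-2-enoate, via arylacetyl chloride 12 (not isolated), via acetylenic triketone 13 (not isolated)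
Conditions: 11, 1-chloro-N,N,2-trimethylprop-1-en-1-amine, CH2Cl2, 0 °C to rt; then added to 7, MgCl2, pyridine, CH2Cl2, 0 °C to rt; then DMAP (cat.), rt
Reagents that add atoms: none
Why: Magnesium-enolate C-acylation of an active methylene compound followed by 6-endo-dig oxa-Michael closure of the acetylenic β-diketone to a 4-pyranone, where C4 of 7 is its only acidic position, chelation to magnesium steers the acid chloride (made under neutral conditions so that the acetal survives) to carbon, and only the enol oxygen of the arylacetyl group can reach the ynone β-carbon, which places the arylmethyl group on the carbon next to the ring oxygen.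

Step 8
Reactants: 14 methyl (E)-3-{2-[2-(benzyloxy)-5-(1,3-dioxolan-2-yl)benzyl]-6-[4-(benzyloxy)-3-methoxyphenyl]-4-oxo-4H-pyran-3-yl}-3-methoxyprop-2-enoate
Product: 16 8-[2-(benzyloxy)-5-(1,3-dioxolan-2-yl)phenyl]-2-[4-(benzyloxy)-3-methoxyphenyl]-7-hydroxy-5-methoxy-4H-chromen-4-one, via 8H-chromene-4,7-dione tautomer 15 (not isolated)
Conditions: LiN(SiMe3)2 (3 equiv), THF, −78 °C to 0 °C; aq. NH4Cl
Reagents that add atoms: none
Why: Proposed new method: the C8'' methylene of 14 is acidified twice over, by its aryl group and, through the C8a''=C4a'' double bond, by the C4'' carbonyl, and no other C–H competes, so LiN(SiMe3)2 should give the extended enolate, which attacks the ester carbon C7'' held cis to the pyranone by the E enol ether; expulsion of methoxide gives dienone 15, which a second equivalent of base converts into the C7'' phenoxide while C5'' keeps its methyl ether. The closest known reactions are Claisen cyclisations of pyranone-masked poly-β-carbonyl chains to phenols and benzannulations of 3-acyl-2-methylchromones through the vinylogous methyl anion; new here is a β-methoxyacrylate ester as the electrophile on a monocyclic 6-arylmethyl-4-pyranone. Ring A of unit 2 closes in a 6-exo-trig mode, the ester carbonyl oxygen remaining outside the new ring. No stereocentre is created, since the transient C8'' centre of 15 disappears on aromatisation, which also makes the closure irreversible. The step needs regiocontrol of the aryl group and chemoselective attack at the ester: the first is fixed by connectivity, because the arylmethyl carbon is already bonded to C8a'' and a 6-aryl isomer cannot form, and the second by ring size, because addition to C5'' would close a four-membered ring. Should some Z enol ether be present, the lithium methoxide released can equilibrate it by addition–elimination at C5''.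

Step 9
Reactants: 16 8-[2-(benzyloxy)-5-(1,3-dioxolan-2-yl)phenyl]-2-[4-(benzyloxy)-3-methoxyphenyl]-7-hydroxy-5-methoxy-4H-chromen-4-one
Product: 17 7-(benzyloxy)-8-[2-(benzyloxy)-5-(1,3-dioxolan-2-yl)phenyl]-2-[4-(benzyloxy)-3-methoxyphenyl]-5-methoxy-4H-chromen-4-one
Conditions: BnBr, K2CO3, DMF, rt to 40 °C
Reagents that add atoms: benzyl bromide, BrCc1ccccc1
Why: Williamson etherification of the acidic C7'' phenol protects it through the base- and iodine-mediated steps with a group that leaves in the final step together with the other benzyl ethers.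

Step 10
Reactants: 17 7-(benzyloxy)-8-[2-(benzyloxy)-5-(1,3-dioxolan-2-yl)phenyl]-2-[4-(benzyloxy)-3-methoxyphenyl]-5-methoxy-4H-chromen-4-one
Product: 18 4-(benzyloxy)-3-{7-(benzyloxy)-2-[4-(benzyloxy)-3-methoxyphenyl]-5-methoxy-4-oxo-4H-chromen-8-yl}benzaldehyde
Conditions: 1 M HCl, THF, rt
Reagents that add atoms: water, O
Why: Acid-catalysed acetal hydrolysis releases the aryl aldehyde, and the aryl ethers and the flavone are stable to dilute aqueous acid.

Step 11
Reactants: 19 2',4',6'-trihydroxyacetophenone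
Product: 20 1-[2,4-bis(benzyloxy)-6-hydroxyphenyl]ethan-1-one
Conditions: BnBr (2.1 equiv), K2CO3, DMF, rt
Reagents that add atoms: benzyl bromide, BrCc1ccccc1
Why: Williamson etherification with two equivalents of halide benzylates the para hydroxyl and one ortho hydroxyl, while the remaining ortho hydroxyl is held in a hydrogen bond to the ketone and stays free for the later ring closure.

Step 12
Reactants: 18 4-(benzyloxy)-3-{7-(benzyloxy)-2-[4-(benzyloxy)-3-methoxyphenyl]-5-methoxy-4-oxo-4H-chromen-8-yl}benzaldehyde; 20 1-[2,4-bis(benzyloxy)-6-hydroxyphenyl]ethan-1-one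
Product: 21 (E)-3-(4-(benzyloxy)-3-{7-(benzyloxy)-2-[4-(benzyloxy)-3-methoxyphenyl]-5-methoxy-4-oxo-4H-chromen-8-yl}phenyl)-1-[2,4-bis(benzyloxy)-6-hydroxyphenyl]prop-2-en-1-one
Conditions: KOH, EtOH/THF, rt; then dilute HCl to pH 5
Reagents that add atoms: none
Why: Claisen–Schmidt condensation, in which the acetophenone enolate adds to the non-enolisable aryl aldehyde and dehydration gives the conjugated chalcone with the thermodynamically favoured E alkene.

Step 13
Reactants: 21 (E)-3-(4-(benzyloxy)-3-{7-(benzyloxy)-2-[4-(benzyloxy)-3-methoxyphenyl]-5-methoxy-4-oxo-4H-chromen-8-yl}phenyl)-1-[2,4-bis(benzyloxy)-6-hydroxyphenyl]prop-2-en-1-one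
Product: 22 5,7-bis(benzyloxy)-2-(4-(benzyloxy)-3-{7-(benzyloxy)-2-[4-(benzyloxy)-3-methoxyphenyl]-5-methoxy-4-oxo-4H-chromen-8-yl}phenyl)-4H-chromen-4-one
Conditions: I2 (cat.), DMSO, 130 °C
Reagents that add atoms: none
Why: Iodine-catalysed oxidative cyclisation of a 2'-hydroxychalcone in DMSO, the standard closure of the flavone ring C, in which DMSO is the terminal oxidant and aryl benzyl and methyl ethers are tolerated.

Step 14
Reactants: 22 5,7-bis(benzyloxy)-2-(4-(benzyloxy)-3-{7-(benzyloxy)-2-[4-(benzyloxy)-3-methoxyphenyl]-5-methoxy-4-oxo-4H-chromen-8-yl}phenyl)-4H-chromen-4-one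
Product: 23 8-[5-(5,7-dihydroxy-4-oxo-4H-chromen-2-yl)-2-hydroxyphenyl]-5,7-dihydroxy-2-(4-hydroxy-3-methoxyphenyl)-4H-chromen-4-one (CNP0179340.0)
Conditions: BCl3, pentamethylbenzene, CH2Cl2, −78 °C to rt; MeOH quench
Reagents that add atoms: none
Why: Lewis-acid ether cleavage, in which BCl3 removes all five benzyl groups while pentamethylbenzene traps the benzyl cations before they can alkylate the electron-rich rings, and the C5'' methyl ether is cleaved through its six-membered boron chelate with the C4'' carbonyl whereas the unchelated C3''' methyl ether should stay.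

**Compound list**

1 | 4-(benzyloxy)-3-methoxybenzaldehyde (O-benzylvanillin) | O=Cc1ccc(OCc2ccccc2)c(OC)c1 | starting material
2 | 1-(benzyloxy)-4-(2,2-dibromoethenyl)-2-methoxybenzene | COc1cc(C=C(Br)Br)ccc1OCc1ccccc1 | intermediate
3 | lithium [4-(benzyloxy)-3-methoxyphenyl]acetylide (not isolated) | [Li]C#Cc1ccc(OCc2ccccc2)c(OC)c1 | intermediate
4 | 3-[4-(benzyloxy)-3-methoxyphenyl]-N-methoxy-N-methylprop-2-ynamide | CON(C)C(=O)C#Cc1ccc(OCc2ccccc2)c(OC)c1 | intermediate
5 | methyl (E)-3-methoxybut-2-enoate | CO/C(C)=C/C(=O)OC | starting material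
6 | lithium dienolate of 5, lithium 1,3-dimethoxybuta-1,3-dien-1-olate (not isolated) | C=C(OC)C=C(OC)O[Li] | intermediate
7 | methyl (E)-7-[4-(benzyloxy)-3-methoxyphenyl]-3-methoxy-5-oxohept-2-en-6-ynoate | COC(=O)/C=C(/OC)CC(=O)C#Cc1ccc(OCc2ccccc2)c(OC)c1 | intermediate
8 | 4-(benzyloxy)-3-bromobenzaldehyde | O=Cc1ccc(OCc2ccccc2)c(Br)c1 | starting material
9 | 2-[4-(benzyloxy)-3-bromophenyl]-1,3-dioxolane | Brc1cc(C2OCCO2)ccc1OCc1ccccc1 | intermediate
10 | ethyl [2-(benzyloxy)-5-(1,3-dioxolan-2-yl)phenyl]acetate | CCOC(=O)Cc1cc(C2OCCO2)ccc1OCc1ccccc1 | intermediate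
11 | [2-(benzyloxy)-5-(1,3-dioxolan-2-yl)phenyl]acetic acid | OC(=O)Cc1cc(C2OCCO2)ccc1OCc1ccccc1 | intermediate
12 | [2-(benzyloxy)-5-(1,3-dioxolan-2-yl)phenyl]acetyl chloride (not isolated) | O=C(Cl)Cc1cc(C2OCCO2)ccc1OCc1ccccc1 | intermediate
13 | methyl (E)-4-{[2-(benzyloxy)-5-(1,3-dioxolan-2-yl)phenyl]acetyl}-7-[4-(benzyloxy)-3-methoxyphenyl]-3-methoxy-5-oxohept-2-en-6-ynoate, drawn as the triketo tautomer (not isolated) | COC(=O)/C=C(/OC)C(C(=O)Cc1cc(C2OCCO2)ccc1OCc1ccccc1)C(=O)C#Cc1ccc(OCc2ccccc2)c(OC)c1 | intermediate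
14 | methyl (E)-3-{2-[2-(benzyloxy)-5-(1,3-dioxolan-2-yl)benzyl]-6-[4-(benzyloxy)-3-methoxyphenyl]-4-oxo-4H-pyran-3-yl}-3-methoxyprop-2-enoate | COC(=O)/C=C(/OC)c1c(Cc2cc(C3OCCO3)ccc2OCc2ccccc2)oc(-c2ccc(OCc3ccccc3)c(OC)c2)cc1=O | intermediate
15 | 8-[2-(benzyloxy)-5-(1,3-dioxolan-2-yl)phenyl]-2-[4-(benzyloxy)-3-methoxyphenyl]-5-methoxy-8H-chromene-4,7-dione (not isolated) | COC1=CC(=O)C(c2cc(C3OCCO3)ccc2OCc2ccccc2)c2oc(-c3ccc(OCc4ccccc4)c(OC)c3)cc(=O)c21 | intermediate
16 | 8-[2-(benzyloxy)-5-(1,3-dioxolan-2-yl)phenyl]-2-[4-(benzyloxy)-3-methoxyphenyl]-7-hydroxy-5-methoxy-4H-chromen-4-one | COc1cc(-c2cc(=O)c3c(OC)cc(O)c(-c4cc(C5OCCO5)ccc4OCc4ccccc4)c3o2)ccc1OCc1ccccc1 | intermediate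
17 | 7-(benzyloxy)-8-[2-(benzyloxy)-5-(1,3-dioxolan-2-yl)phenyl]-2-[4-(benzyloxy)-3-methoxyphenyl]-5-methoxy-4H-chromen-4-one | COc1cc(-c2cc(=O)c3c(OC)cc(OCc4ccccc4)c(-c4cc(C5OCCO5)ccc4OCc4ccccc4)c3o2)ccc1OCc1ccccc1 | intermediate
18 | 4-(benzyloxy)-3-{7-(benzyloxy)-2-[4-(benzyloxy)-3-methoxyphenyl]-5-methoxy-4-oxo-4H-chromen-8-yl}benzaldehyde | COc1cc(-c2cc(=O)c3c(OC)cc(OCc4ccccc4)c(-c4cc(C=O)ccc4OCc4ccccc4)c3o2)ccc1OCc1ccccc1 | intermediate
19 | 2',4',6'-trihydroxyacetophenone | CC(=O)c1c(O)cc(O)cc1O | starting material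
20 | 1-[2,4-bis(benzyloxy)-6-hydroxyphenyl]ethan-1-one | CC(=O)c1c(O)cc(OCc2ccccc2)cc1OCc1ccccc1 | intermediate
21 | (E)-3-(4-(benzyloxy)-3-{7-(benzyloxy)-2-[4-(benzyloxy)-3-methoxyphenyl]-5-methoxy-4-oxo-4H-chromen-8-yl}phenyl)-1-[2,4-bis(benzyloxy)-6-hydroxyphenyl]prop-2-en-1-one | COc1cc(-c2cc(=O)c3c(OC)cc(OCc4ccccc4)c(-c4cc(/C=C/C(=O)c5c(O)cc(OCc6ccccc6)cc5OCc5ccccc5)ccc4OCc4ccccc4)c3o2)ccc1OCc1ccccc1 | intermediate
22 | 5,7-bis(benzyloxy)-2-(4-(benzyloxy)-3-{7-(benzyloxy)-2-[4-(benzyloxy)-3-methoxyphenyl]-5-methoxy-4-oxo-4H-chromen-8-yl}phenyl)-4H-chromen-4-one | COc1cc(-c2cc(=O)c3c(OC)cc(OCc4ccccc4)c(-c4cc(-c5cc(=O)c6c(OCc7ccccc7)cc(OCc7ccccc7)cc6o5)ccc4OCc4ccccc4)c3o2)ccc1OCc1ccccc1 | intermediate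
23 | 8-[5-(5,7-dihydroxy-4-oxo-4H-chromen-2-yl)-2-hydroxyphenyl]-5,7-dihydroxy-2-(4-hydroxy-3-methoxyphenyl)-4H-chromen-4-one (CNP0179340.0) | COc1cc(-c2cc(=O)c3c(O)cc(O)c(-c4cc(-c5cc(=O)c6c(O)cc(O)cc6o5)ccc4O)c3o2)ccc1O | target

**Step count and risks**

Total step count: 14.
Longest linear sequence: 10 steps (steps 1, 2, 3, 7, 8, 9, 10, 12, 13, 14; the arm through steps 4, 5, 6 is equally long).

Steps most likely to fail:

1. Step 8, the step proposed as a new method. The extended enolate may form but attack the donor-substituted ester only sluggishly, so that intermolecular condensation or opening of the pyranone by the lithium methoxide overtakes ring closure. The fallback uses known chemistry, sets out from 9 and 1 and returns at 17.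
   - Bromide 9 would be converted by Miyaura borylation (B2pin2, Pd(dppf)Cl2, KOAc, dioxane, 90 °C) into 2-[4-(benzyloxy)-3-(4,4,5,5-tetramethyl-1,3,2-dioxaborolan-2-yl)phenyl]-1,3-dioxolane F1.
   - Purchased 1-(2,4-dihydroxy-6-methoxyphenyl)ethan-1-one would be benzylated at its unchelated hydroxyl (BnBr, K2CO3, acetone) to 1-[4-(benzyloxy)-2-hydroxy-6-methoxyphenyl]ethan-1-one F2.
   - F2 would be iodinated ortho to the free hydroxyl (benzyltrimethylammonium dichloroiodate, CaCO3, CH2Cl2/MeOH) to 1-[4-(benzyloxy)-2-hydroxy-3-iodo-6-methoxyphenyl]ethan-1-one F3.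
   - F3 would be condensed with aldehyde 1 (KOH, EtOH) to (E)-1-[4-(benzyloxy)-2-hydroxy-3-iodo-6-methoxyphenyl]-3-[4-(benzyloxy)-3-methoxyphenyl]prop-2-en-1-one F4 and cyclised (I2, DMSO, 130 °C) to 7-(benzyloxy)-2-[4-(benzyloxy)-3-methoxyphenyl]-8-iodo-5-methoxy-4H-chromen-4-one F5.
   - Suzuki–Miyaura coupling of F5 with F1 (Pd(OAc)2, SPhos, K3PO4, toluene/H2O, 100 °C) would give 17.
   - The price is that the position of the aryl group then rests on the regioselectivity of the iodination.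

2. Step 7. O-acylation of the magnesium enolate, ketene formation and self-condensation of the enolisable acid chloride, or lactonisation of the enolate of 7 onto its own ester to a 4-methoxy-2-pyranone may outrun C-acylation. The fallback inverts the order of the two acylations so that the acid chloride carries no α-hydrogen; it sets out from 11, 6 and 2 and returns at 14 through the same triketone 13.
   - Acid 11 would be coupled with N,O-dimethylhydroxylamine hydrochloride (EDC·HCl, i-Pr2NEt, CH2Cl2) to 2-[2-(benzyloxy)-5-(1,3-dioxolan-2-yl)phenyl]-N-methoxy-N-methylacetamide F6.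
   - F6 would acylate dienolate 6 (THF, −78 °C) to methyl (E)-6-[2-(benzyloxy)-5-(1,3-dioxolan-2-yl)phenyl]-3-methoxy-5-oxohex-2-enoate F7.
   - Dibromoalkene 2 would be taken through acetylide 3 (n-BuLi, THF, −78 °C) and CO2 to 3-[4-(benzyloxy)-3-methoxyphenyl]prop-2-ynoic acid F8, and on with (COCl)2 and catalytic DMF to 3-[4-(benzyloxy)-3-methoxyphenyl]prop-2-ynoyl chloride F9.
   - C-acylation of F7 with F9 (MgCl2, pyridine, CH2Cl2), the classical route from β-dicarbonyl compounds and arylpropioloyl chlorides to 4-pyranones, should lead to 13 and on to 14.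

3. Step 12. During the slow condensation of the hindered, electron-rich acetophenone, hydroxide may add to C2'' of the finished flavone of unit 2 and open its ring C. The fallback builds ring C of unit 1 by acyl transfer; it sets out from 18 and 20 and returns at 22.
   - Pinnick oxidation of 18 (NaClO2, NaH2PO4, 2-methylbut-2-ene, t-BuOH/H2O) would give 4-(benzyloxy)-3-{7-(benzyloxy)-2-[4-(benzyloxy)-3-methoxyphenyl]-5-methoxy-4-oxo-4H-chromen-8-yl}benzoic acid F10.
   - Steglich esterification of F10 with 20 (EDC·HCl, DMAP, CH2Cl2) would give 2-acetyl-3,5-bis(benzyloxy)phenyl 4-(benzyloxy)-3-{7-(benzyloxy)-2-[4-(benzyloxy)-3-methoxyphenyl]-5-methoxy-4-oxo-4H-chromen-8-yl}benzoate F11.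
   - Baker–Venkataraman rearrangement with a non-nucleophilic base (LiN(SiMe3)2, THF, −78 °C to rt) would give 1-(4-(benzyloxy)-3-{7-(benzyloxy)-2-[4-(benzyloxy)-3-methoxyphenyl]-5-methoxy-4-oxo-4H-chromen-8-yl}phenyl)-3-[2,4-bis(benzyloxy)-6-hydroxyphenyl]propane-1,3-dione F12.
   - Acid-catalysed cyclodehydration of F12 (TsOH, toluene, 80 °C) would give 22.

**Further compounds**

F1 | step 8 | 2-[4-(benzyloxy)-3-(4,4,5,5-tetramethyl-1,3,2-dioxaborolan-2-yl)phenyl]-1,3-dioxolane | CC1(C)OB(c2cc(C3OCCO3)ccc2OCc2ccccc2)OC1(C)C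
F2 | step 8 | 1-[4-(benzyloxy)-2-hydroxy-6-methoxyphenyl]ethan-1-one | CC(=O)c1c(O)cc(OCc2ccccc2)cc1OC
F3 | step 8 | 1-[4-(benzyloxy)-2-hydroxy-3-iodo-6-methoxyphenyl]ethan-1-one | CC(=O)c1c(O)c(I)c(OCc2ccccc2)cc1OC
F4 | step 8 | (E)-1-[4-(benzyloxy)-2-hydroxy-3-iodo-6-methoxyphenyl]-3-[4-(benzyloxy)-3-methoxyphenyl]prop-2-en-1-one | COc1cc(/C=C/C(=O)c2c(O)c(I)c(OCc3ccccc3)cc2OC)ccc1OCc1ccccc1
F5 | step 8 | 7-(benzyloxy)-2-[4-(benzyloxy)-3-methoxyphenyl]-8-iodo-5-methoxy-4H-chromen-4-one | COc1cc(-c2cc(=O)c3c(OC)cc(OCc4ccccc4)c(I)c3o2)ccc1OCc1ccccc1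
F6 | step 7 | 2-[2-(benzyloxy)-5-(1,3-dioxolan-2-yl)phenyl]-N-methoxy-N-methylacetamide | CON(C)C(=O)Cc1cc(C2OCCO2)ccc1OCc1ccccc1
F7 | step 7 | methyl (E)-6-[2-(benzyloxy)-5-(1,3-dioxolan-2-yl)phenyl]-3-methoxy-5-oxohex-2-enoate | COC(=O)/C=C(/OC)CC(=O)Cc1cc(C2OCCO2)ccc1OCc1ccccc1
F8 | step 7 | 3-[4-(benzyloxy)-3-methoxyphenyl]prop-2-ynoic acid | OC(=O)C#Cc1ccc(OCc2ccccc2)c(OC)c1
F9 | step 7 | 3-[4-(benzyloxy)-3-methoxyphenyl]prop-2-ynoyl chloride | O=C(Cl)C#Cc1ccc(OCc2ccccc2)c(OC)c1
F10 | step 12 | 4-(benzyloxy)-3-{7-(benzyloxy)-2-[4-(benzyloxy)-3-methoxyphenyl]-5-methoxy-4-oxo-4H-chromen-8-yl}benzoic acid | COc1cc(-c2cc(=O)c3c(OC)cc(OCc4ccccc4)c(-c4cc(C(=O)O)ccc4OCc4ccccc4)c3o2)ccc1OCc1ccccc1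
F11 | step 12 | 2-acetyl-3,5-bis(benzyloxy)phenyl 4-(benzyloxy)-3-{7-(benzyloxy)-2-[4-(benzyloxy)-3-methoxyphenyl]-5-methoxy-4-oxo-4H-chromen-8-yl}benzoate | COc1cc(-c2cc(=O)c3c(OC)cc(OCc4ccccc4)c(-c4cc(C(=O)Oc5cc(OCc6ccccc6)cc(OCc6ccccc6)c5C(C)=O)ccc4OCc4ccccc4)c3o2)ccc1OCc1ccccc1
F12 | step 12 | 1-(4-(benzyloxy)-3-{7-(benzyloxy)-2-[4-(benzyloxy)-3-methoxyphenyl]-5-methoxy-4-oxo-4H-chromen-8-yl}phenyl)-3-[2,4-bis(benzyloxy)-6-hydroxyphenyl]propane-1,3-dione | COc1cc(-c2cc(=O)c3c(OC)cc(OCc4ccccc4)c(-c4cc(C(=O)CC(=O)c5c(O)cc(OCc6ccccc6)cc5OCc5ccccc5)ccc4OCc4ccccc4)c3o2)ccc1OCc1ccccc1
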